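**Retrosynthetic overview**

- Ester ⇒ 4,6-diol + 4-methoxybenzoyl chloride (only the secondary allylic OH is acylated); the (6S)-carbinol ⇒ 7-en-6-one by hydroxyl-directed hydride delivery.
- 7-En-6-one ⇒ 9-en-6-one (hydrogenation, then dehydrogenation on the C7/C8 side).
- Both rings in one step: 9-en-6-one ⇒ acyclic epoxy enol silane. Intramolecular (4+3) cycloaddition of the oxyallyl unit C5–C6–C7 onto the (E,E)-diene C8–C9–C10–C1 forms C1–C5 and C7–C8, so the five- and seven-membered rings close together and C1, C4, C5 are set.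
- Epoxy ketone ⇒ (S)-allylic alcohol (directed epoxidation, oxidation) ⇒ Negishi union of a dienyl iodide (from but-3-yn-1-ol and (E)-1-bromopropene) with a (Z)-iodoalkenol (from 3-methylbut-1-yne, made chiral by asymmetric transfer hydrogenation).

Convention: bicyclic compounds carry daucane locants (C1 quaternary ring-fusion carbon with methyl, C2, C3, C4 bearing OH and isopropyl, C5 ring-fusion CH, C6 oxygenated, C7=C8 with methyl on C8, C9, C10); the same locants label the future positions in the acyclic precursors.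

**Step 1**
Reactants: 1 but-3-yn-1-ol; 2 (E)-1-bromoprop-1-ene
Product: 4 (3E,5E)-3-methylhepta-3,5-dien-1-ol, via alkenylalane 3 (not isolated)
Conditions: Me3Al (3 equiv), Cp2ZrCl2 (0.25 equiv), ClCH2CH2Cl, 0 to 23 °C; then 2, Pd(PPh3)4 (5 mol %), ZnCl2, THF, 23 °C
Reagents that add atoms: trimethylaluminium, C[Al](C)C
Why: Negishi zirconium-catalysed carboalumination adds methyl and aluminium syn across the alkyne, and the Pd-catalysed cross-coupling of the alkenylalane with the (E)-bromide goes with retention at both sp2 carbons, fixing the (3E,5E) geometry.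

**Step 2**
Reactants: 4 (3E,5E)-3-methylhepta-3,5-dien-1-ol
Product: 5 (3E,5E)-1-iodo-3-methylhepta-3,5-diene
Conditions: I2, PPh3, imidazole, CH2Cl2, 0 °C
Reagents that add atoms: iodine, II
Why: Appel iodination (SN2 on the primary alkoxyphosphonium) leaves the diene untouched.

**Step 3**
Reactants: 6 3-methylbut-1-yne; 7 N-methoxy-N-methylacetamide
Product: 9 5-methylhex-3-yn-2-one, via lithium acetylide 8 (not isolated)
Conditions: n-BuLi, THF, −78 °C; then 7, −78 to 0 °C
Reagents that add atoms: none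
Why: Acylation of the lithium acetylide with a Weinreb amide stops at the ketone because the chelated tetrahedral adduct survives until work-up.

**Step 4**
Reactants: 9 5-methylhex-3-yn-2-one
Product: 10 (2S)-5-methylhex-3-yn-2-ol
Conditions: RuCl[(S,S)-TsDPEN](p-cymene) (0.5 mol %), i-PrOH, 25 °C
Reagents that add atoms: none
Why: Noyori asymmetric transfer hydrogenation of an alkynyl methyl ketone with the (S,S)-catalyst gives the (S)-propargylic alcohol in high ee; this is the only external source of chirality in the route.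

**Step 5**
Reactants: 10 (2S)-5-methylhex-3-yn-2-ol
Product: 12 (2S,3Z)-4-iodo-5-methylhex-3-en-2-ol, via cyclic alkenylalanate 11 (not isolated)
Conditions: NaAlH2(OCH2CH2OMe)2, THF, 0 to 25 °C; then I2, −78 °C
Reagents that add atoms: iodine, II
Why: Hydroxyl-directed trans-hydroalumination places aluminium on the distal alkyne carbon inside a five-membered alanate, and iodinolysis with retention gives the (Z)-iodide with iodine cis to the carbinol carbon.

**Step 6**
Reactants: 5 (3E,5E)-1-iodo-3-methylhepta-3,5-diene; 12 (2S,3Z)-4-iodo-5-methylhex-3-en-2-ol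
Product: 14 (2S,3E,7E,9E)-7-methyl-4-(propan-2-yl)undeca-3,7,9-trien-2-ol, via alkylzinc iodide 13 (not isolated)
Conditions: 5, Zn dust, LiCl, THF, 40 °C; then 12, Pd(OAc)2 (2 mol %), SPhos (4 mol %), THF, 25 °C
Reagents that add atoms: none
Why: Negishi sp3–sp2 cross-coupling proceeds with retention of alkene geometry, so the dienyl chain ends cis and the isopropyl group trans to the carbinol carbon (3E), and the alkylzinc tolerates the free hydroxyl.

**Step 7**
Reactants: 14 (2S,3E,7E,9E)-7-methyl-4-(propan-2-yl)undeca-3,7,9-trien-2-ol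
Product: 15 (1S)-1-[(2R,3R)-3-[(3E,5E)-3-methylhepta-3,5-dien-1-yl]-3-(propan-2-yl)oxiran-2-yl]ethan-1-ol
Conditions: VO(acac)2 (3 mol %), t-BuOOH, toluene, 0 °C
Reagents that add atoms: tert-butyl hydroperoxide, CC(C)(C)OO
Why: Vanadium-catalysed hydroxyl-directed epoxidation touches only the allylic alkene; allylic 1,3-strain holds the carbinol H in the alkene plane so oxygen is delivered syn to the (S)-hydroxyl (threo isomer, minor erythro isomer removed by chromatography), and the syn addition sets C4 (final) and C5 (inverted in step 9).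

**Step 8**
Reactants: 15 (1S)-1-[(2R,3R)-3-[(3E,5E)-3-methylhepta-3,5-dien-1-yl]-3-(propan-2-yl)oxiran-2-yl]ethan-1-ol
Product: 16 1-[(2S,3R)-3-[(3E,5E)-3-methylhepta-3,5-dien-1-yl]-3-(propan-2-yl)oxiran-2-yl]ethan-1-one
Conditions: Dess–Martin periodinane, CH2Cl2, 0 to 23 °C
Reagents that add atoms: none
Why: Dess–Martin oxidation of the secondary alcohol gives the epoxy ketone without touching the epoxide or the diene.

**Step 9**
Reactants: 16 1-[(2S,3R)-3-[(3E,5E)-3-methylhepta-3,5-dien-1-yl]-3-(propan-2-yl)oxiran-2-yl]ethan-1-one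
Product: 19 (1R,4R,5R,8R)-4-hydroxy-1,8-dimethyl-4-(propan-2-yl)bicyclo[5.3.0]dec-9-en-6-one, via triethylsilyl enol ether 17 (not isolated), via triethylsilyl-protected cycloadduct 18 (not isolated)
Conditions: Et3SiOTf (1.3 equiv), Et3N (1.2 equiv), CH2Cl2, −78 to −40 °C; then HF·pyridine, THF, 0 °C
Reagents that add atoms: none
Why: Proposed new method: this extends the silyl-triflate-triggered intramolecular (4+3) cycloaddition of epoxy enol silanes (closest known type: tethered furans and cyclic dienes) to an acyclic diene with a fully substituted terminus; silyl activation lets diene carbon C1 open the epoxide at C5 from the backside (inversion at C5, C4 untouched, so O4 ends cis to C6) while enol-silane carbon C7 closes onto C8, and with the tether on the E position of the diene the extended transition state needed for the second bond puts the C1 methyl anti to H5 (trans fusion), so both rings form together; the C8 configuration is inconsequential.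

**Step 10**
Reactants: 19 (1R,4R,5R,8R)-4-hydroxy-1,8-dimethyl-4-(propan-2-yl)bicyclo[5.3.0]dec-9-en-6-one
Product: 20 (1S,4R,5R,8S)-4-hydroxy-1,8-dimethyl-4-(propan-2-yl)bicyclo[5.3.0]decan-6-one
Conditions: H2 (1 atm), Pd on carbon (10 wt%), EtOAc, 23 °C
Reagents that add atoms: none
Why: Heterogeneous hydrogenation saturates the only alkene (cis-disubstituted C9=C10); ketone and tertiary alcohol are inert and the C8 stereocentre is removed in the next step.

**Step 11**
Reactants: 20 (1S,4R,5R,8S)-4-hydroxy-1,8-dimethyl-4-(propan-2-yl)bicyclo[5.3.0]decan-6-one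
Product: 22 (1S,4R,5R)-4-hydroxy-1,8-dimethyl-4-(propan-2-yl)bicyclo[5.3.0]dec-7-en-6-one, via bis(trimethylsilyl) enol ether 21 (not isolated)
Conditions: LiN(iPr)2 (2.3 equiv), Me3SiCl, THF, −78 °C; then Pd(OAc)2 (10 mol %), O2 (1 atm), DMSO, 25 °C; 1 M HCl work-up
Reagents that add atoms: none
Why: Saegusa–Ito dehydrogenation (catalytic variant) can only give the C7=C8 enone because C5 is flanked by two quaternary carbons and has no β-hydrogen; C5 stays trans-fused, which should also be the thermodynamic arrangement (isopropyl anti to C6, OH···O=C hydrogen bond).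

**Step 12**
Reactants: 22 (1S,4R,5R)-4-hydroxy-1,8-dimethyl-4-(propan-2-yl)bicyclo[5.3.0]dec-7-en-6-one
Product: 24 (1S,4R,5S,6S)-1,8-dimethyl-4-(propan-2-yl)bicyclo[5.3.0]dec-7-ene-4,6-diol, via alkoxyhydroborate 23 (not isolated)
Conditions: Me4NBH(OAc)3, MeCN/AcOH (1:1), −30 °C
Reagents that add atoms: none
Why: Evans–Saksena directed reduction: the C4 hydroxyl exchanges onto boron and delivers hydride intramolecularly to the face of the C6 carbonyl on which O4 lies, giving the anti-1,3-diol, that is the (6S)-alcohol with O6 cis to H5.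

**Step 13**
Reactants: 24 (1S,4R,5S,6S)-1,8-dimethyl-4-(propan-2-yl)bicyclo[5.3.0]dec-7-ene-4,6-diol; 25 4-methoxybenzoyl chloride
Product: 26 (1S,4R,5S,6S)-4-hydroxy-1,8-dimethyl-4-(propan-2-yl)bicyclo[5.3.0]dec-7-en-6-yl 4-methoxybenzoate
Conditions: pyridine, 4-(dimethylamino)pyridine (10 mol %), CH2Cl2, 0 to 23 °C
Reagents that add atoms: none
Why: Nucleophile-catalysed acylation esterifies only the secondary allylic alcohol; the hindered tertiary alcohol does not react.

**Compound list**

1 | but-3-yn-1-ol | C#CCCO | starting material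
2 | (E)-1-bromoprop-1-ene | C/C=C/Br | starting material
3 | dimethyl[(1E)-4-(dimethylalumanyloxy)-2-methylbut-1-en-1-yl]alumane | C[Al](C)/C=C(\C)CCO[Al](C)C | intermediate
4 | (3E,5E)-3-methylhepta-3,5-dien-1-ol | OCC/C(C)=C/C=C/C | intermediate
5 | (3E,5E)-1-iodo-3-methylhepta-3,5-diene | ICC/C(C)=C/C=C/C | intermediate
6 | 3-methylbut-1-yne | CC(C)C#C | starting material
7 | N-methoxy-N-methylacetamide | CC(=O)N(C)OC | starting material
8 | lithium 3-methylbut-1-yn-1-ide | [Li]C#CC(C)C | intermediate
9 | 5-methylhex-3-yn-2-one | CC(=O)C#CC(C)C | intermediate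
10 | (2S)-5-methylhex-3-yn-2-ol | C[C@H](O)C#CC(C)C | intermediate
11 | sodium (5S)-2,2-bis(2-methoxyethoxy)-5-methyl-3-(propan-2-yl)-2,5-dihydro-1,2-oxaluminol-2-uide (Al on the isopropyl-bearing alkene carbon, ring O from the carbinol) | C[C@@H]1O[Al-](OCCOC)(OCCOC)C(C(C)C)=C1.[Na+] | intermediate
12 | (2S,3Z)-4-iodo-5-methylhex-3-en-2-ol | C[C@H](O)/C=C(\I)C(C)C | intermediate
13 | [(3E,5E)-3-methylhepta-3,5-dien-1-yl]zinc iodide | I[Zn]CC/C(C)=C/C=C/C | intermediate
14 | (2S,3E,7E,9E)-7-methyl-4-(propan-2-yl)undeca-3,7,9-trien-2-ol | C[C@H](O)/C=C(/C(C)C)CC/C(C)=C/C=C/C | intermediate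
15 | (1S)-1-[(2R,3R)-3-[(3E,5E)-3-methylhepta-3,5-dien-1-yl]-3-(propan-2-yl)oxiran-2-yl]ethan-1-ol | C[C@H](O)[C@H]1O[C@@]1(C(C)C)CC/C(C)=C/C=C/C | intermediate
16 | 1-[(2S,3R)-3-[(3E,5E)-3-methylhepta-3,5-dien-1-yl]-3-(propan-2-yl)oxiran-2-yl]ethan-1-one | CC(=O)[C@H]1O[C@@]1(C(C)C)CC/C(C)=C/C=C/C | intermediate
17 | triethylsilyl enol ether of 16 (2-silyloxyprop-1-en-2-yl on the oxirane, epoxide as in 16) | C=C(O[Si](CC)(CC)CC)[C@H]1O[C@@]1(C(C)C)CC/C(C)=C/C=C/C | intermediate
18 | (1R,4R,5R,8R)-1,8-dimethyl-4-(propan-2-yl)-4-(triethylsilyloxy)bicyclo[5.3.0]dec-9-en-6-one (daucane numbering) | O=C2C[C@@H](C)C=C[C@@]3(C)CC[C@@](O[Si](CC)(CC)CC)(C(C)C)[C@H]23 | intermediate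
19 | (1R,4R,5R,8R)-4-hydroxy-1,8-dimethyl-4-(propan-2-yl)bicyclo[5.3.0]dec-9-en-6-one (daucane numbering; trans-fused, 4-OH cis to C1-methyl) | O=C2C[C@@H](C)C=C[C@@]3(C)CC[C@@](O)(C(C)C)[C@H]23 | intermediate
20 | (1S,4R,5R,8S)-4-hydroxy-1,8-dimethyl-4-(propan-2-yl)bicyclo[5.3.0]decan-6-one | O=C2C[C@@H](C)CC[C@@]3(C)CC[C@@](O)(C(C)C)[C@H]23 | intermediate
21 | 4-O,6-O-bis(trimethylsilyl) 6-en-6-ol ether of 20 (C6=C7 enol ether, stereocentres as in 20) | C[Si](C)(C)OC2=C[C@@H](C)CC[C@@]3(C)CC[C@@](O[Si](C)(C)C)(C(C)C)[C@H]23 | intermediate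
22 | (1S,4R,5R)-4-hydroxy-1,8-dimethyl-4-(propan-2-yl)bicyclo[5.3.0]dec-7-en-6-one | O=C2C=C(C)CC[C@@]3(C)CC[C@@](O)(C(C)C)[C@H]23 | intermediate
23 | tetramethylammonium diacetoxy(hydrido)borate ester of 22 at O4 | O=C2C=C(C)CC[C@@]3(C)CC[C@@](O[BH-](OC(C)=O)OC(C)=O)(C(C)C)[C@H]23.C[N+](C)(C)C | intermediate
24 | (1S,4R,5S,6S)-1,8-dimethyl-4-(propan-2-yl)bicyclo[5.3.0]dec-7-ene-4,6-diol | O[C@H]2C=C(C)CC[C@@]3(C)CC[C@@](O)(C(C)C)[C@H]23 | intermediate
25 | 4-methoxybenzoyl chloride | COc1ccc(C(Cl)=O)cc1 | starting material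
26 | (1S,4R,5S,6S)-4-hydroxy-1,8-dimethyl-4-(propan-2-yl)bicyclo[5.3.0]dec-7-en-6-yl 4-methoxybenzoate | COc1ccc(C(=O)O[C@H]2C=C(C)CC[C@@]3(C)CC[C@@](O)(C(C)C)[C@H]23)cc1 | target

**Totals**

Total step count: 13. Longest linear sequence: 11 steps (steps 3 to 13).

**Steps most likely to fail, with fallbacks**

Step 9 (the cycloaddition). Risks are closure of C7 onto C10 instead of C8 (a five-membered ring), cis ring fusion, or acid-induced rearrangement of the epoxide before the hindered C1 terminus can attack. The fallback sets out from 16. SmI2 (THF/MeOH, −78 °C) cleaves the epoxide C–O bond next to the carbonyl and gives (4S,7E,9E)-4-hydroxy-7-methyl-4-(propan-2-yl)undeca-7,9-dien-2-one F1 with C4 intact. LiN(iPr)2 followed by N-chlorosuccinimide chlorinates the methyl terminus to (4S,7E,9E)-1-chloro-4-hydroxy-7-methyl-4-(propan-2-yl)undeca-7,9-dien-2-one F2. Et3N in CF3CH2OH then generates the free oxyallyl cation under basic, protic conditions, and its (4+3) addition across the tethered diene is steered at C5 by the neighbouring C4 stereocentre instead of by epoxide inversion. This comes back to the route at 19.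

Step 7 (directed epoxidation). The threo preference of vanadium catalysis is moderate, and any erythro isomer carried through step 8 becomes the enantiomer of 16. The fallback sets out from 14. MnO2 oxidises it to (3E,7E,9E)-7-methyl-4-(propan-2-yl)undeca-3,7,9-trien-2-one F3, and a catalyst-controlled nucleophilic epoxidation (La(OiPr)3/BINOL/Ph3As=O, t-BuOOH, with the BINOL enantiomer chosen for the (2S,3R)-epoxide) replaces substrate control by reagent control. This comes back to the route at 16.

Step 12 (directed reduction). Ligand exchange at the hindered tertiary hydroxyl may be slow, and an external hydride may attack the other face. The fallback sets out from 22. NaBH4 with CeCl3·7H2O reduces the enone without relying on delivery; if this gives the C6 epimer (1S,4R,5S,6R)-1,8-dimethyl-4-(propan-2-yl)bicyclo[5.3.0]dec-7-ene-4,6-diol F4, a Mitsunobu esterification with 4-methoxybenzoic acid (PPh3, diisopropyl azodicarboxylate) inverts C6 and installs the ester in the same step. This comes back to the route at 26.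

**Further compounds**

F1 | step 9 | (4S,7E,9E)-4-hydroxy-7-methyl-4-(propan-2-yl)undeca-7,9-dien-2-one | CC(=O)C[C@](O)(C(C)C)CC/C(C)=C/C=C/C
F2 | step 9 | (4S,7E,9E)-1-chloro-4-hydroxy-7-methyl-4-(propan-2-yl)undeca-7,9-dien-2-one | ClCC(=O)C[C@](O)(C(C)C)CC/C(C)=C/C=C/C
F3 | step 7 | (3E,7E,9E)-7-methyl-4-(propan-2-yl)undeca-3,7,9-trien-2-one | CC(=O)/C=C(/C(C)C)CC/C(C)=C/C=C/C
F4 | step 12 | (1S,4R,5S,6R)-1,8-dimethyl-4-(propan-2-yl)bicyclo[5.3.0]dec-7-ene-4,6-diol | O[C@@H]2C=C(C)CC[C@@]3(C)CC[C@@](O)(C(C)C)[C@H]23
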